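**Retrosynthetic overview**

1. Rings A and B are identical 14-membered macrodiolides (ring numbering O1, C2(=O), C3=C4, C5(OH), C6(Me), O7, C8(=O), C9, C10, C11(=O), C12, C13, C14(Me)), each bonded through C9 to C3 of the pyrandione ring C. Both C9–C3 bonds are cut by a retro double Michael addition, giving two molecules of one macrocyclic (E)-enedione and one (S)-pyrandione; this three-component union is the last C–C event.
2. The enabling feature in the macrocycle is the C11 ketone and the C14–O1 ester joined by the C12–C13 bridge. C12 is the α′-carbon of the C8–C11 4-oxo-2-enoate, so it is the CH2 terminus of that unit's cross-conjugated silyl dienol ether. C13–C14 is (S)-3-hydroxybutanoic acid minus CO2. The C12–C13 bond is therefore made by a ring-closing decarboxylative radical alkylation that returns the enedione directly.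
3. The seco ester is assembled by esterification from three acid-level pieces: a (Z)-4,5-dihydroxyhex-2-enoate unit built from ethyl (S)-lactate and a propiolate (Felkin–Anh alkynylation, Lindlar reduction), (E)-4-oxopent-2-enoic acid, and tert-butyl (S)-3-hydroxybutanoate.
4. Ring order: the 14-membered ring (step 12, product used twice), then ring C (step 14), then union at the quaternary carbon (step 15, no new ring), then desilylation.

Key step: step 12

Remark: the R configuration at C9 in both rings is assumed to be the one that peripheral attack on the macrocyclic (E)-enedione delivers, as the biogenetic relationship suggests.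

**Route**

Step 1
Reactants: 1 ethyl (S)-lactate
Product: 2 ethyl (2S)-2-[(triethylsilyl)oxy]propanoate
Conditions: TESCl, imidazole, CH2Cl2, 0 → 23 °C
Reagents that add atoms: chlorotriethylsilane, CC[Si](Cl)(CC)CC
Why: O-silylation of the secondary alcohol gives a non-chelating TES ether that can later be removed in the presence of a TBS ether, and the S stereocentre is untouched.

Step 2
Reactants: 2 ethyl (2S)-2-[(triethylsilyl)oxy]propanoate
Product: 3 (2S)-2-[(triethylsilyl)oxy]propanal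
Conditions: i-Bu2AlH (1.05 equiv), CH2Cl2, −78 °C; aq. sodium potassium tartrate; used crude
Reagents that add atoms: none
Why: Low-temperature partial reduction of the ester with i-Bu2AlH stops at the aluminium hemiacetal and should give the α-silyloxy aldehyde without epimerisation when it is used at once.

Step 3
Reactants: 4 propiolic acid, 5 tert-butyl (3S)-3-hydroxybutanoate
Product: 6 tert-butyl (3S)-3-(prop-2-ynoyloxy)butanoate
Conditions: DCC, DMAP (5 mol %), CH2Cl2, −20 → 0 °C
Reagents that add atoms: none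
Why: Steglich esterification at low temperature acylates the secondary alcohol with retention at the carbinol carbon (future C14) and keeps the alkyne C–H for the next step.

Step 4
Reactants: 6 tert-butyl (3S)-3-(prop-2-ynoyloxy)butanoate, 3 (2S)-2-[(triethylsilyl)oxy]propanal
Product: 7 tert-butyl (3S)-3-{[(4R,5S)-4-hydroxy-5-[(triethylsilyl)oxy]hex-2-ynoyl]oxy}butanoate
Conditions: LiN(SiMe3)2 (1.0 equiv), THF, −78 °C; then 3; AcOH quench at −78 °C
Reagents that add atoms: none
Why: Addition of the lithium acetylide of a propiolate ester to the α-silyloxy aldehyde under Felkin–Anh (non-chelation) control should favour the anti (4R,5S) propargylic alcohol, and the syn epimer is removed by chromatography.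

Step 5
Reactants: 7 tert-butyl (3S)-3-{[(4R,5S)-4-hydroxy-5-[(triethylsilyl)oxy]hex-2-ynoyl]oxy}butanoate
Product: 8 tert-butyl (3S)-3-{[(4R,5S)-4-[(tert-butyldimethylsilyl)oxy]-5-[(triethylsilyl)oxy]hex-2-ynoyl]oxy}butanoate
Conditions: TBSOTf, 2,6-lutidine, CH2Cl2, −78 → 0 °C
Reagents that add atoms: tert-butyldimethylsilyl trifluoromethanesulfonate, CC(C)(C)[Si](C)(C)OS(=O)(=O)C(F)(F)F
Why: Silyl triflate silylation protects the hindered propargylic alcohol (future C5–OH) as a TBS ether that outlasts the more labile TES ether.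

Step 6
Reactants: 8 tert-butyl (3S)-3-{[(4R,5S)-4-[(tert-butyldimethylsilyl)oxy]-5-[(triethylsilyl)oxy]hex-2-ynoyl]oxy}butanoate
Product: 9 tert-butyl (3S)-3-{[(2Z,4R,5S)-4-[(tert-butyldimethylsilyl)oxy]-5-[(triethylsilyl)oxy]hex-2-enoyl]oxy}butanoate
Conditions: H2 (1 atm), Pd/CaCO3 poisoned with Pb(OAc)2 (Lindlar catalyst), quinoline, EtOAc, 23 °C
Reagents that add atoms: none
Why: Lindlar semi-hydrogenation adds H2 syn to the alkyne and gives the Z-enoate, with no other reducible group in the molecule at this stage.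

Step 7
Reactants: 9 tert-butyl (3S)-3-{[(2Z,4R,5S)-4-[(tert-butyldimethylsilyl)oxy]-5-[(triethylsilyl)oxy]hex-2-enoyl]oxy}butanoate
Product: 10 tert-butyl (3S)-3-{[(2Z,4R,5S)-4-[(tert-butyldimethylsilyl)oxy]-5-hydroxyhex-2-enoyl]oxy}butanoate
Conditions: HF·pyridine, excess pyridine, THF, 0 °C; used at once
Reagents that add atoms: none
Why: Buffered fluoride desilylation cleaves the TES ether much faster than the secondary TBS ether, and the near-neutral medium should limit lactonisation of the Z-δ-hydroxy enoate.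

Step 8
Reactants: 10 tert-butyl (3S)-3-{[(2Z,4R,5S)-4-[(tert-butyldimethylsilyl)oxy]-5-hydroxyhex-2-enoyl]oxy}butanoate, 11 (2E)-4-oxopent-2-enoic acid
Product: 12 tert-butyl (3S)-3-{[(2Z,4R,5S)-4-[(tert-butyldimethylsilyl)oxy]-5-{[(2E)-4-oxopent-2-enoyl]oxy}hex-2-enoyl]oxy}butanoate
Conditions: N,N'-diisopropylcarbodiimide, DMAP (10 mol %), CH2Cl2, 0 °C
Reagents that add atoms: none
Why: Steglich esterification acylates the free hydroxyl (future O7) with the enedione acid, after which six-membered lactonisation is no longer possible.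

Step 9
Reactants: 12 tert-butyl (3S)-3-{[(2Z,4R,5S)-4-[(tert-butyldimethylsilyl)oxy]-5-{[(2E)-4-oxopent-2-enoyl]oxy}hex-2-enoyl]oxy}butanoate
Product: 13 (3S)-3-{[(2Z,4R,5S)-4-[(tert-butyldimethylsilyl)oxy]-5-{[(2E)-4-oxopent-2-enoyl]oxy}hex-2-enoyl]oxy}butanoic acid
Conditions: TFA/CH2Cl2 (1:4), 0 °C
Reagents that add atoms: none
Why: Acidolysis of the tert-butyl ester (E1 loss of 2-methylpropene) frees the acid, while the TBS ether, flanked by two carbons bearing electron-withdrawing groups, should survive cold anhydrous acid.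

Step 10
Reactants: 13 (3S)-3-{[(2Z,4R,5S)-4-[(tert-butyldimethylsilyl)oxy]-5-{[(2E)-4-oxopent-2-enoyl]oxy}hex-2-enoyl]oxy}butanoic acid
Product: 14 1,3-dioxoisoindolin-2-yl (3S)-3-{[(2Z,4R,5S)-4-[(tert-butyldimethylsilyl)oxy]-5-{[(2E)-4-oxopent-2-enoyl]oxy}hex-2-enoyl]oxy}butanoate
Conditions: N-hydroxyphthalimide, N,N'-diisopropylcarbodiimide, CH2Cl2, 0 → 23 °C
Reagents that add atoms: N-hydroxyphthalimide, O=C1N(O)C(=O)c2ccccc12
Why: Carbodiimide coupling with N-hydroxyphthalimide gives the redox-active N-acyloxyphthalimide ester needed for reductive decarboxylation.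

Step 11
Reactants: 14 1,3-dioxoisoindolin-2-yl (3S)-3-{[(2Z,4R,5S)-4-[(tert-butyldimethylsilyl)oxy]-5-{[(2E)-4-oxopent-2-enoyl]oxy}hex-2-enoyl]oxy}butanoate
Product: 15 1,3-dioxoisoindolin-2-yl (3S)-3-{[(2Z,4R,5S)-4-[(tert-butyldimethylsilyl)oxy]-5-{[(2E)-4-[(tert-butyldimethylsilyl)oxy]penta-2,4-dienoyl]oxy}hex-2-enoyl]oxy}butanoate
Conditions: TBSOTf (1.2 equiv), Et3N (1.5 equiv), CH2Cl2, −78 → −20 °C; filtration through Et3N-deactivated silica
Reagents that add atoms: tert-butyldimethylsilyl trifluoromethanesulfonate, CC(C)(C)[Si](C)(C)OS(=O)(=O)C(F)(F)F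
Why: Soft enolisation of the methyl ketone with silyl triflate and tertiary amine gives the cross-conjugated 2-silyloxy diene, which is the only possible enol silane because the other α-carbon is vinylic.

Step 12
Reactants: 15 1,3-dioxoisoindolin-2-yl (3S)-3-{[(2Z,4R,5S)-4-[(tert-butyldimethylsilyl)oxy]-5-{[(2E)-4-[(tert-butyldimethylsilyl)oxy]penta-2,4-dienoyl]oxy}hex-2-enoyl]oxy}butanoate
Product: 16 (3Z,5R,6S,9E,14S)-5-[(tert-butyldimethylsilyl)oxy]-6,14-dimethyl-1,7-dioxacyclotetradeca-3,9-diene-2,8,11-trione (macrocyclic enedione)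
Conditions: fac-Ir(ppy)3 (1 mol %), MeCN (2 mM, syringe-pump addition of 15), 450 nm LEDs, 25 °C, Ar
Reagents that add atoms: none
Why: Proposed new method: the photoexcited trivalent iridium complex transfers one electron to the N-acyloxyphthalimide, which fragments to phthalimide anion, CO2 and a primary radical at C13; this nucleophilic radical adds to C12, the unsubstituted terminus of the 2-silyloxy dienoate, and the resulting silyloxyallyl radical is oxidised by the tetravalent iridium complex and desilylated by phthalimide anion to the (E)-enedione, so the cycle is redox-neutral. The closest known reaction types are the photoredox decarboxylative alkylation of silyl enol ethers with N-acyloxyphthalimides, decarboxylative radical macrocyclisation onto Michael acceptors, and 1,6-addition of alkyl radicals to dienoates. The 14-membered ring closes in a 14-endo-trig radical mode. No new stereocentre is formed: C14 is carried over from 5, and the C9=C10 bond should keep its E geometry because it remains part of the allyl system and E is the more stable enedione. The step needs attack at C12 rather than at the Z-enoate or at C9/C10, and cyclisation rather than 1,2-acyloxy shift, hydrogen abstraction or oligomerisation; C12 is the only unhindered CH2 terminus and gives a doubly stabilised (silyloxyallyl, ester-conjugated) radical, the ester tether disfavours small-ring closure onto C3/C4, and high dilution with slow addition suppresses intermolecular paths.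

Step 13
Reactants: 17 methyl (3S)-3-hydroxybutanoate, 18 tert-butyl acetate
Product: 19 tert-butyl (5S)-5-hydroxy-3-oxohexanoate
Conditions: LiN(i-Pr)2 (3.3 equiv), 18 (3.3 equiv), THF, −78 → −30 °C; AcOH quench
Reagents that add atoms: none
Why: Claisen condensation of the methyl ester with excess lithium tert-butyl acetate enolate gives the δ-hydroxy-β-keto ester without involving the carbinol stereocentre.

Step 14
Reactants: 19 tert-butyl (5S)-5-hydroxy-3-oxohexanoate
Product: 20 (6S)-6-methyldihydro-2H-pyran-2,4(3H)-dione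
Conditions: TFA, CH2Cl2, 23 °C
Reagents that add atoms: none
Why: Acid-mediated loss of the tert-butyl group and lactonisation of the δ-hydroxy acid closes the six-membered β-keto lactone (ring C) with the S centre intact.

Step 15
Reactants: 16 macrocyclic enedione (2.1 equiv), 20 (6S)-6-methyldihydro-2H-pyran-2,4(3H)-dione
Product: 22 (6S)-3,3-bis{(3Z,5R,6S,9R,14S)-5-[(tert-butyldimethylsilyl)oxy]-6,14-dimethyl-2,8,11-trioxo-1,7-dioxacyclotetradec-3-en-9-yl}-6-methyldihydro-2H-pyran-2,4(3H)-dione, via mono-Michael adduct 21 (not isolated)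
Conditions: i-Pr2NEt (0.3 equiv), MeCN (0.3 M), 23 → 40 °C
Reagents that add atoms: none
Why: Base-mediated double Michael addition of C3 of the cyclic 1,3-dicarbonyl to C9 (the carbon β to the ketone) of two enedione rings builds the quaternary carbon, and each C9 centre should be set R by peripheral attack on the exposed face of the E-enone held in the 14-membered ring, with reversibility of the addition allowing equilibration to the more stable adduct.

Step 16
Reactants: 22 bis-TBS ether of the target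
Product: 23 (6S)-3,3-bis[(3Z,5R,6S,9R,14S)-5-hydroxy-6,14-dimethyl-2,8,11-trioxo-1,7-dioxacyclotetradec-3-en-9-yl]-6-methyldihydro-2H-pyran-2,4(3H)-dione (target)
Conditions: HF·pyridine, pyridine, THF, 0 → 23 °C
Reagents that add atoms: none
Why: Fluoride desilylation under buffered, weakly acidic conditions should free the two C5 hydroxyls without base-induced retro-Michael reaction or translactonisation.

**Compound list**

1 | ethyl (S)-lactate | CCOC(=O)[C@H](C)O | starting material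
2 | ethyl (2S)-2-[(triethylsilyl)oxy]propanoate | CCOC(=O)[C@H](C)O[Si](CC)(CC)CC | intermediate
3 | (2S)-2-[(triethylsilyl)oxy]propanal | O=C[C@H](C)O[Si](CC)(CC)CC | intermediate
4 | propiolic acid | C#CC(=O)O | starting material
5 | tert-butyl (3S)-3-hydroxybutanoate | C[C@H](O)CC(=O)OC(C)(C)C | starting material
6 | tert-butyl (3S)-3-(prop-2-ynoyloxy)butanoate | C#CC(=O)O[C@@H](C)CC(=O)OC(C)(C)C | intermediate
7 | tert-butyl (3S)-3-{[(4R,5S)-4-hydroxy-5-[(triethylsilyl)oxy]hex-2-ynoyl]oxy}butanoate | C[C@H](O[Si](CC)(CC)CC)[C@H](O)C#CC(=O)O[C@@H](C)CC(=O)OC(C)(C)C | intermediate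
8 | tert-butyl (3S)-3-{[(4R,5S)-4-[(tert-butyldimethylsilyl)oxy]-5-[(triethylsilyl)oxy]hex-2-ynoyl]oxy}butanoate | C[C@H](O[Si](CC)(CC)CC)[C@H](O[Si](C)(C)C(C)(C)C)C#CC(=O)O[C@@H](C)CC(=O)OC(C)(C)C | intermediate
9 | tert-butyl (3S)-3-{[(2Z,4R,5S)-4-[(tert-butyldimethylsilyl)oxy]-5-[(triethylsilyl)oxy]hex-2-enoyl]oxy}butanoate | C[C@H](O[Si](CC)(CC)CC)[C@H](O[Si](C)(C)C(C)(C)C)/C=C\C(=O)O[C@@H](C)CC(=O)OC(C)(C)C | intermediate
10 | tert-butyl (3S)-3-{[(2Z,4R,5S)-4-[(tert-butyldimethylsilyl)oxy]-5-hydroxyhex-2-enoyl]oxy}butanoate | C[C@H](O)[C@H](O[Si](C)(C)C(C)(C)C)/C=C\C(=O)O[C@@H](C)CC(=O)OC(C)(C)C | intermediate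
11 | (2E)-4-oxopent-2-enoic acid | CC(=O)/C=C/C(=O)O | starting material
12 | tert-butyl (3S)-3-{[(2Z,4R,5S)-4-[(tert-butyldimethylsilyl)oxy]-5-{[(2E)-4-oxopent-2-enoyl]oxy}hex-2-enoyl]oxy}butanoate | C[C@H](OC(=O)/C=C/C(C)=O)[C@H](O[Si](C)(C)C(C)(C)C)/C=C\C(=O)O[C@@H](C)CC(=O)OC(C)(C)C | intermediate
13 | (3S)-3-{[(2Z,4R,5S)-4-[(tert-butyldimethylsilyl)oxy]-5-{[(2E)-4-oxopent-2-enoyl]oxy}hex-2-enoyl]oxy}butanoic acid | C[C@H](OC(=O)/C=C/C(C)=O)[C@H](O[Si](C)(C)C(C)(C)C)/C=C\C(=O)O[C@@H](C)CC(=O)O | intermediate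
14 | 1,3-dioxoisoindolin-2-yl (3S)-3-{[(2Z,4R,5S)-4-[(tert-butyldimethylsilyl)oxy]-5-{[(2E)-4-oxopent-2-enoyl]oxy}hex-2-enoyl]oxy}butanoate | C[C@H](OC(=O)/C=C/C(C)=O)[C@H](O[Si](C)(C)C(C)(C)C)/C=C\C(=O)O[C@@H](C)CC(=O)ON1C(=O)c2ccccc2C1=O | intermediate
15 | 1,3-dioxoisoindolin-2-yl (3S)-3-{[(2Z,4R,5S)-4-[(tert-butyldimethylsilyl)oxy]-5-{[(2E)-4-[(tert-butyldimethylsilyl)oxy]penta-2,4-dienoyl]oxy}hex-2-enoyl]oxy}butanoate | C[C@H](OC(=O)/C=C/C(=C)O[Si](C)(C)C(C)(C)C)[C@H](O[Si](C)(C)C(C)(C)C)/C=C\C(=O)O[C@@H](C)CC(=O)ON1C(=O)c2ccccc2C1=O | intermediate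
16 | (3Z,5R,6S,9E,14S)-5-[(tert-butyldimethylsilyl)oxy]-6,14-dimethyl-1,7-dioxacyclotetradeca-3,9-diene-2,8,11-trione | C[C@H]1CCC(=O)/C=C/C(=O)O[C@@H](C)[C@H](O[Si](C)(C)C(C)(C)C)/C=C\C(=O)O1 | intermediate
17 | methyl (3S)-3-hydroxybutanoate | C[C@H](O)CC(=O)OC | starting material
18 | tert-butyl acetate | CC(=O)OC(C)(C)C | starting material
19 | tert-butyl (5S)-5-hydroxy-3-oxohexanoate | C[C@H](O)CC(=O)CC(=O)OC(C)(C)C | intermediate
20 | (6S)-6-methyldihydro-2H-pyran-2,4(3H)-dione | C[C@H]1CC(=O)CC(=O)O1 | intermediate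
21 | (6S)-3-{(3Z,5R,6S,9R,14S)-5-[(tert-butyldimethylsilyl)oxy]-6,14-dimethyl-2,8,11-trioxo-1,7-dioxacyclotetradec-3-en-9-yl}-6-methyldihydro-2H-pyran-2,4(3H)-dione (mono-Michael adduct, C3 of ring C enolisable) | C[C@H]1CCC(=O)C[C@H](C2C(=O)C[C@H](C)OC2=O)C(=O)O[C@@H](C)[C@H](O[Si](C)(C)C(C)(C)C)/C=C\C(=O)O1 | intermediate
22 | (6S)-3,3-bis{(3Z,5R,6S,9R,14S)-5-[(tert-butyldimethylsilyl)oxy]-6,14-dimethyl-2,8,11-trioxo-1,7-dioxacyclotetradec-3-en-9-yl}-6-methyldihydro-2H-pyran-2,4(3H)-dione | C[C@@H]1OC(=O)[C@@H](C2([C@H]3CC(=O)CC[C@H](C)OC(=O)/C=C\[C@@H](O[Si](C)(C)C(C)(C)C)[C@H](C)OC3=O)C(=O)C[C@H](C)OC2=O)CC(=O)CC[C@H](C)OC(=O)/C=C\[C@H]1O[Si](C)(C)C(C)(C)C | intermediate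
23 | (6S)-3,3-bis[(3Z,5R,6S,9R,14S)-5-hydroxy-6,14-dimethyl-2,8,11-trioxo-1,7-dioxacyclotetradec-3-en-9-yl]-6-methyldihydro-2H-pyran-2,4(3H)-dione | C[C@@H]1OC(=O)[C@@H](C2([C@H]3CC(=O)CC[C@H](C)OC(=O)/C=C\[C@@H](O)[C@H](C)OC3=O)C(=O)C[C@H](C)OC2=O)CC(=O)CC[C@H](C)OC(=O)/C=C\[C@H]1O | target

**Step count and risks**

Total step count: 16. Longest linear sequence: 13 steps (steps 1, 2, 4–12, 15, 16, from ethyl (S)-lactate).

Steps most likely to fail:

1. Step 12 (proposed new method). The C13 radical may be quenched by hydrogen abstraction, rearrange by 1,2-acyloxy shift, or react intermolecularly faster than it closes the 14-membered ring. Its addition to the silyloxy diene terminus may also be slow, and the enedione product may suffer light-induced E/Z scrambling. The fallback uses known chemistry to make the same C12–C13 bond; it sets out from 3 and returns at 16. Propiolic acid 4 is esterified (DCC) with commercial (S)-but-3-en-2-ol to give (2S)-but-3-en-2-yl prop-2-ynoate F1. Its lithium acetylide adds to 3 under Felkin–Anh control to give propargylic alcohol F2. TBSOTf gives bis-silyl ether F3, and HF·pyridine removes the TES group at the alkyne stage to give alcohol F4. F4 opens (S)-2-acetoxysuccinic anhydride at the carbonyl next to the acetoxy group (DMAP, pyridine) to give hemiester F5, and Lindlar semi-hydrogenation gives Z-enoate acid F6. The acid chloride, made with 1-chloro-N,N,2-trimethylprop-1-en-1-amine, is coupled with tributyl(vinyl)stannane (Pd2(dba)3, tri(2-furyl)phosphine, Stille acylation) to give vinyl ketone F7. Ring-closing metathesis (second-generation Hoveyda–Grubbs catalyst, toluene, 1 mM, 80 °C) joins C12 and C13 as an (E)-enone in macrocycle F8. Conjugate reduction with [(Ph3P)CuH]6 saturates only this enone to give acetoxy ketone F9, and Et3N-induced E1cB loss of acetic acid gives 16.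

2. Step 15. The reaction may stall after the first addition, because the second addition creates a quaternary carbon between two tertiary centres and is reversible, and facial selectivity at C9 may be poor. The fallback sets out from 16 and 20 and returns at 22. One equivalent of 16 and 20 with catalytic Et3N give mono-adduct 21, which is now isolated. TMSCl/Et3N converts its β-keto lactone enol into silyl enol ether F10. Mukaiyama–Michael addition of F10 to a second equivalent of 16, promoted by Sc(OTf)3 at −78 °C (irreversible, kinetically controlled), followed by aqueous work-up, gives 22.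

3. Step 7 (with step 8). Once the hydroxyl is free, the Z-δ-hydroxy enoate can cyclise by intramolecular transesterification to the six-membered lactone, with loss of the 3-hydroxybutanoate. The fallback sets out from 8 and returns at 12. HF·pyridine is applied to alkyne 8, whose geometry forbids lactonisation, to give alcohol F11. F11 opens (S)-2-acetoxysuccinic anhydride (DMAP, pyridine) to give hemiester F12, and Lindlar semi-hydrogenation gives Z-enoate acid F13. The acid chloride (same chloroenamine) reacts with MeMgBr and Fe(acac)3 (3 mol %) at −78 °C to give methyl ketone F14, and Et3N eliminates acetic acid (E1cB) to give 12.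

Further compounds
F1 | step 12 | (2S)-but-3-en-2-yl prop-2-ynoate | C#CC(=O)O[C@@H](C)C=C
F2 | step 12 | (2S)-but-3-en-2-yl (4R,5S)-4-hydroxy-5-[(triethylsilyl)oxy]hex-2-ynoate | C[C@H](O[Si](CC)(CC)CC)[C@H](O)C#CC(=O)O[C@@H](C)C=C
F3 | step 12 | (2S)-but-3-en-2-yl (4R,5S)-4-[(tert-butyldimethylsilyl)oxy]-5-[(triethylsilyl)oxy]hex-2-ynoate | C[C@H](O[Si](CC)(CC)CC)[C@H](O[Si](C)(C)C(C)(C)C)C#CC(=O)O[C@@H](C)C=C
F4 | step 12 | (2S)-but-3-en-2-yl (4R,5S)-4-[(tert-butyldimethylsilyl)oxy]-5-hydroxyhex-2-ynoate | C[C@H](O)[C@H](O[Si](C)(C)C(C)(C)C)C#CC(=O)O[C@@H](C)C=C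
F5 | step 12 | (3S)-3-acetoxy-4-{[(2S,3R)-6-{[(2S)-but-3-en-2-yl]oxy}-3-[(tert-butyldimethylsilyl)oxy]-6-oxohex-4-yn-2-yl]oxy}-4-oxobutanoic acid | C[C@H](OC(=O)[C@H](CC(=O)O)OC(C)=O)[C@H](O[Si](C)(C)C(C)(C)C)C#CC(=O)O[C@@H](C)C=C
F6 | step 12 | (3S)-3-acetoxy-4-{[(2S,3R,4Z)-6-{[(2S)-but-3-en-2-yl]oxy}-3-[(tert-butyldimethylsilyl)oxy]-6-oxohex-4-en-2-yl]oxy}-4-oxobutanoic acid | C[C@H](OC(=O)[C@H](CC(=O)O)OC(C)=O)[C@H](O[Si](C)(C)C(C)(C)C)/C=C\C(=O)O[C@@H](C)C=C
F7 | step 12 | (2S)-but-3-en-2-yl (2Z,4R,5S)-5-{[(2S)-2-acetoxy-4-oxohex-5-enoyl]oxy}-4-[(tert-butyldimethylsilyl)oxy]hex-2-enoate | C[C@H](OC(=O)[C@H](CC(=O)C=C)OC(C)=O)[C@H](O[Si](C)(C)C(C)(C)C)/C=C\C(=O)O[C@@H](C)C=C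
F8 | step 12 | (3Z,5R,6S,9S,12E,14S)-9-acetoxy-5-[(tert-butyldimethylsilyl)oxy]-6,14-dimethyl-1,7-dioxacyclotetradeca-3,12-diene-2,8,11-trione | C[C@H]1/C=C/C(=O)C[C@H](OC(C)=O)C(=O)O[C@@H](C)[C@H](O[Si](C)(C)C(C)(C)C)/C=C\C(=O)O1
F9 | step 12 | (3Z,5R,6S,9S,14S)-9-acetoxy-5-[(tert-butyldimethylsilyl)oxy]-6,14-dimethyl-1,7-dioxacyclotetradec-3-ene-2,8,11-trione | C[C@H]1CCC(=O)C[C@H](OC(C)=O)C(=O)O[C@@H](C)[C@H](O[Si](C)(C)C(C)(C)C)/C=C\C(=O)O1
F10 | step 15 | (6S)-3-{(3Z,5R,6S,9R,14S)-5-[(tert-butyldimethylsilyl)oxy]-6,14-dimethyl-2,8,11-trioxo-1,7-dioxacyclotetradec-3-en-9-yl}-6-methyl-4-[(trimethylsilyl)oxy]-5,6-dihydro-2H-pyran-2-one | C[C@H]1CCC(=O)C[C@H](C2=C(O[Si](C)(C)C)C[C@H](C)OC2=O)C(=O)O[C@@H](C)[C@H](O[Si](C)(C)C(C)(C)C)/C=C\C(=O)O1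
F11 | step 7 | tert-butyl (3S)-3-{[(4R,5S)-4-[(tert-butyldimethylsilyl)oxy]-5-hydroxyhex-2-ynoyl]oxy}butanoate | C[C@H](O)[C@H](O[Si](C)(C)C(C)(C)C)C#CC(=O)O[C@@H](C)CC(=O)OC(C)(C)C
F12 | step 7 | (3S)-3-acetoxy-4-{[(2S,3R)-6-{[(2S)-4-(tert-butoxy)-4-oxobutan-2-yl]oxy}-3-[(tert-butyldimethylsilyl)oxy]-6-oxohex-4-yn-2-yl]oxy}-4-oxobutanoic acid | C[C@H](OC(=O)[C@H](CC(=O)O)OC(C)=O)[C@H](O[Si](C)(C)C(C)(C)C)C#CC(=O)O[C@@H](C)CC(=O)OC(C)(C)C
F13 | step 7 | (3S)-3-acetoxy-4-{[(2S,3R,4Z)-6-{[(2S)-4-(tert-butoxy)-4-oxobutan-2-yl]oxy}-3-[(tert-butyldimethylsilyl)oxy]-6-oxohex-4-en-2-yl]oxy}-4-oxobutanoic acid | C[C@H](OC(=O)[C@H](CC(=O)O)OC(C)=O)[C@H](O[Si](C)(C)C(C)(C)C)/C=C\C(=O)O[C@@H](C)CC(=O)OC(C)(C)C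
F14 | step 7 | tert-butyl (3S)-3-{[(2Z,4R,5S)-5-{[(2S)-2-acetoxy-4-oxopentanoyl]oxy}-4-[(tert-butyldimethylsilyl)oxy]hex-2-enoyl]oxy}butanoate | C[C@H](OC(=O)[C@H](CC(C)=O)OC(C)=O)[C@H](O[Si](C)(C)C(C)(C)C)/C=C\C(=O)O[C@@H](C)CC(=O)OC(C)(C)C
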